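## Structural features

The target is a eudesmane diester, numbered as follows: ring A is C1–C2–C3–C4–C5–C10, ring B is C5–C6–C7–C8–C9–C10, C14 is the methyl on C10, C15 the methyl on C4, and C11–C13 the isopropyl group on C7. Read literally, the SMILES gives 3R,4S,5S,7R,10R. H5 and C14 therefore lie on the same (β) face and the rings are cis-fused at C5–C10, C15 and the isopropyl group are also β, and the angelate on C3 and the acetate on C4 are both α, cis to each other and on the concave face, the side on which C6 and C9 leave ring A. C3, C4, C5 and C10 form an unbroken row of four stereocentres, two of them fully substituted (C4 and C10), while C7 stands alone next to the C8 ketone and can be epimerised. Two chair–chair conformers matter: conformer S (C14 equatorial and C9 axial on ring A, C4 axial on ring B) and its ring-flipped partner N (C14 and C6 axial on ring A). The target should sit in S, with O4 axial and O3 and the 7β-isopropyl group equatorial, because N would hold C14 and C15 syn-diaxial. The fragile groups are the (Z)-2-methylbut-2-enoate (drifts to E under acid, heat or nucleophilic catalysis), the hindered tertiary acetate (hard to make, able to ionise) and C7. The real difficulty is a cis fusion next to a quaternary carbon combined with two C–O bonds on the concave face, with oxygen at C3, C4 and C8 spread over both rings so that no single enone annulation places them. The key step exploits this feature: once the C3/C4 diol is seen as a C3=C4 alkene, O=C8–C7–C6–C5–C4=C3 is a δ,ε-unsaturated ketone, the retron of an oxy-Cope rearrangement, and rejoining C3 to C8 folds ring A and C8–C9 into a bicyclo[2.2.2]octene whose cage allows only the cis C5/C10 relationship and which descends from a mirror-symmetric diketone.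

## Logic of the disconnections

**30 ⇒ 29 ⇒ 26.**
- Bonds cut: O4–acetyl, then O3–angeloyl.
- Reason: the esters are the most fragile groups, and the Z-alkene should see as few steps as possible.
- Gain: 26 has no alkene and no base-labile group, so C7 can be equilibrated there.
- Demand: the equatorial secondary O3–H must be told from the axial tertiary O4–H (easy). The tertiary hydroxyl must then be acylated without isomerising the angelate (hard).

**26 ⇒ 24 ⇒ 21.**
- Bonds cut: C3–O and C4–O. The C7–H/C11–H pair is also taken out again as C7=C11.
- Reason: a C3=C4 alkene is the one precursor from which both carbinol carbons arise in a single operation.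
- Gain: three stereocentres (C3, C4, C7) disappear.
- Demand: both oxygens stand on the concave face, so a reagent that delivers two oxygens directly would come from the convex β face and give the wrong diol. The forward step must put an electrophile on the β face and bring both oxygens in from behind. This is trans-diaxial only in conformer S.
- At the alkene stage, increment counting puts N below S by roughly 1–2 kcal/mol, because of allylic 1,2-strain between C15 and a pseudo-equatorial C6 in S.
- A saturated C7 is therefore expected to settle, kinetically and thermodynamically, as the 7α-isopropyl epimer. That epimer is locked in N, because in S its isopropyl group would be syn-diaxial with C4.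
- C7 is therefore kept trigonal until C4 is tetrahedral. After that only S is populated, and equilibration gives the 7β (7R) epimer.

**21 ⇒ 17 (key).**
- Bonds: C5–C6 is cut and C3–C8 is rejoined, with the π bonds moving to C4=C5 and C6=C7.
- In one sentence, the route is an anionic oxy-Cope rearrangement of 17. That sentence does not describe an annulation route.
- Reason: the cut goes through the hardest element, the C5–C10 fusion.
- Gain: the fusion problem vanishes, because in 17 C5 is a trigonal CH and C10 a bridgehead. The carbonyl at C8, the branch at C7 and the C3=C4 alkene with C15 all follow from connectivity.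
- Demand: the dienyl group on C8 must stand over the C4=C5 bridge.

**17 ⇒ 11 + 14, and 14 ⇒ 12.**
- Bond cut: C7–C8 (carbonyl addition), then C–Br.
- Reason and gain: the route becomes convergent, a C10 ketone plus a C5 nucleophile.
- Demand: attack on the carbonyl face that looks at the alkene bridge, without enolisation.

**11 ⇒ 10 ⇒ 8 ⇒ 6.**
- Bond cut: C4–C15, with C8 taken back to the carbinol level.
- Reason: C4 and C8 become the two oxygenated carbons flanking one bridgehead.
- Gain: the two bridges differ only in oxidation level.
- Demand: regiospecific conversion of a ketone into a methyl-substituted alkene. The cage guarantees this, because the bridgehead cannot be deprotonated.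

**6 ⇒ 5.**
- Bond cut: C8–H.
- Reason and gain: 5 has a mirror plane, so all absolute configuration (C10, then C5 and the rest) comes down to one enantiotopic-group choice.
- Demand: a catalyst that tells the two carbonyl groups apart.

**5 ⇒ 4.**
- Bond cut: bridgehead CH to one carbonyl carbon (the two are equivalent in 5).
- Gain: the cage becomes a monocycle.
- Demand: acylation at the ring CH2 para to the quaternary carbon.

**4 ⇒ 3 ⇒ 1 + 2.**
- Bond cut: C10–CH2 of the side chain, after degrading one carbon.
- Gain: two commercial compounds.
- Demand: conjugate addition to a β,β-disubstituted enone. Racemic material suffices.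

## Other disconnections considered

**Alternative 1:** (the first that comes to mind) Robinson annulation.
- Cut: C1–C10 and C4–C5.
- Forward: Michael addition and aldol condensation of (5R)-2-methyl-5-isopropylcyclohexanone A1 with pent-1-en-3-one A2 to give the eudesm-4-en-3-one A3.
- Ground for rejection: the annulation consumes the only ring-B carbonyl (it becomes C5), so C8 is left without a handle and would need a remote oxidation. C5 emerges trigonal inside the enone, so none of C3, C4 and C5 is set. Turning C4=C5 into C4(O)(CH3)/C5–H with a cis fusion requires reduction followed by re-oxidation at C4. The chosen plan places O8 and the alkene for O3/O4 in the ring-forming step itself.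

**Alternative 2:** biomimetic transannular cyclisation.
- Cut: C5–C10 and C4–O.
- Forward: proton-initiated cyclisation of the (1(10)E,4E)-germacradienone A4, with capture of the C4 cation by water.
- Ground for rejection: the crossed chair–chair array of an E,E-diene closes to a trans fusion, and anti addition across the E C4=C5 bond puts O4 and H5 on the same face. The mechanism therefore leads to the 5α-H diol A5, the C5 epimer of what is needed. The cis series would need the 4Z isomer, and a stereodefined ten-membered ring is a harder problem than the target.

**Alternative 3:** Diels–Alder reaction.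
- Cut: C5–C6 and C9–C10.
- Forward: Lewis-acid-promoted [4+2] addition of the silyloxydiene A6 to 1 (as ring A) to give the cis-decalone A7.
- Merits: a cis fusion, a masked C8 ketone, and a C4 ketone open to methyl addition from the convex face.
- Ground for rejection: a bond must form at the fully substituted β-carbon of a poor dienophile, under Lewis acids that endanger A6. Absolute control needs a chiral catalyst for this hindered pair. C5 of A7 is α to the C4 ketone, so the cis fusion can leak to trans. O3 would enter from the convex (wrong) face and need inversion. In the chosen plan C5 is never enolisable, and the step count is not higher.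

Key step: step 10

Assumption: the SMILES is taken literally, so the target is the cis-fused (5βH) eudesmane, although most natural eudesmanes are trans-fused.
Assumption: a commercial ketoreductase panel contains an anti-Prelog enzyme that reduces 5 to 6; the carbinol configuration itself is irrelevant because step 7 removes it, and the opposite enzyme sense is covered by a fallback.

## Steps

Step 1
Reactants: 1 3-methylcyclohex-2-en-1-one; 2 allyltrimethylsilane
Product: 3 (±)-3-allyl-3-methylcyclohexan-1-one
Conditions: TiCl4, CH2Cl2, −78 °C; then H2O
Reagents that add atoms: none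
Why: Hosomi–Sakurai conjugate allylation, a reaction type that tolerates β,β-disubstituted enones and so builds the quaternary carbon (future C10). The product is racemic, which is harmless because step 3 leads to an achiral compound.

Step 2
Reactants: 3 (±)-3-allyl-3-methylcyclohexan-1-one
Product: 4 (±)-2-(1-methyl-3-oxocyclohexyl)acetic acid
Conditions: RuCl3·xH2O (cat.), NaIO4, MeCN–EtOAc–H2O, rt
Reagents that add atoms: sodium periodate [Na+].[O-]I(=O)(=O)=O
Why: Catalytic ruthenium tetroxide cleavage of a terminal alkene to the carboxylic acid with loss of the terminal carbon; the ketone and the quaternary carbon are inert.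

Step 3
Reactants: 4 (±)-2-(1-methyl-3-oxocyclohexyl)acetic acid
Product: 5 4-methylbicyclo[2.2.2]octane-2,6-dione
Conditions: polyphosphoric acid, AcOH, 100 °C
Reagents that add atoms: none
Why: Intramolecular C-acylation of the ketone enol by the activated side-chain acid; attack through the ring CH2 para to the quaternary carbon closes a six-membered ring, whereas the other α-carbon would give a cyclobutanone. The product has a mirror plane through both bridgeheads and the ethano bridge, so the stereocentre of 4 disappears, and the bridgehead CH between the carbonyl groups cannot enolise.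

Step 4
Reactants: 5 4-methylbicyclo[2.2.2]octane-2,6-dione
Product: 6 (1S,4R,6R)-6-hydroxy-4-methylbicyclo[2.2.2]octan-2-one
Conditions: ketoreductase (anti-Prelog, NADPH-dependent), NADP+ (cat.), i-PrOH, phosphate buffer pH 7, 30 °C
Reagents that add atoms: none
Why: Enzymatic desymmetrisation of a mirror-symmetric diketone by a ketoreductase (short-chain dehydrogenase/reductase class), a reaction type known for bicyclo[2.2.2]octane-2,6-diones. The active site distinguishes the enantiotopic carbonyl groups and thereby fixes both bridgeheads (future C3 and C10, 10R), the source of all absolute configuration; the reduced carbon is the future C8.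

Step 5
Reactants: 6 (1S,4R,6R)-6-hydroxy-4-methylbicyclo[2.2.2]octan-2-one; 7 2,4,6-triisopropylbenzenesulfonohydrazide
Product: 8 (E)-2,4,6-triisopropylbenzenesulfonylhydrazone of 6
Conditions: THF, HCl (cat.), rt
Reagents that add atoms: none
Why: Acid-catalysed hydrazone formation; the secondary alcohol is untouched and the sulfonamide nitrogen settles away from the bridgehead, on the side of the only enolisable CH2.

Step 6
Reactants: 8 (E)-2,4,6-triisopropylbenzenesulfonylhydrazone of 6
Product: 10 (1R,2R,4R)-4,6-dimethylbicyclo[2.2.2]oct-5-en-2-ol, via vinyllithium alkoxide 9 (not isolated)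
Conditions: n-BuLi (3.3 equiv), TMEDA, THF, −78 to 0 °C; MeI, −78 °C; then H2O
Reagents that add atoms: iodomethane CI
Why: Shapiro reaction with alkylation: after O–H and N–H are deprotonated, the third equivalent removes a proton from the CH2 (future C5; the bridgehead is not available), and loss of sulfinate and N2 gives 9 regiospecifically. C-methylation of the vinyllithium (installing C15) should be much faster at −78 °C than O-methylation of the lithium alkoxide.

Step 7
Reactants: 10 (1R,2R,4R)-4,6-dimethylbicyclo[2.2.2]oct-5-en-2-ol
Product: 11 (1R,4R)-4,6-dimethylbicyclo[2.2.2]oct-5-en-2-one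
Conditions: Dess–Martin periodinane, CH2Cl2, rt
Reagents that add atoms: none
Why: Dess–Martin oxidation under neutral conditions; the β,γ-unsaturated ketone cannot move into conjugation because that would need a bridgehead double bond, and the bridgeheads are untouched.

Step 8
Reactants: 12 2-methylbut-1-en-3-yne
Product: 14 2-bromo-3-methylbuta-1,3-diene, via bromoalkenylborane 13 (not isolated)
Conditions: B-Br-9-BBN, CH2Cl2, 0 °C; then AcOH, 0 °C to rt
Reagents that add atoms: B-bromo-9-borabicyclo[3.3.1]nonane BrB1C2CCCC1CCC2
Why: Bromoboration of a terminal alkyne (syn addition, boron on the terminal carbon, alkenes left alone) followed by protonolysis of the alkenyl–boron bond, the known route to 2-bromo-1-alkenes.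

Step 9
Reactants: 11 (1R,4R)-4,6-dimethylbicyclo[2.2.2]oct-5-en-2-one; 14 2-bromo-3-methylbuta-1,3-diene
Product: 17 (1R,2S,4R)-4,6-dimethyl-2-(3-methylbuta-1,3-dien-2-yl)bicyclo[2.2.2]oct-5-en-2-ol, via dienyllithium 15 (not isolated), via dienylcerium dichloride 16 (not isolated)
Conditions: 14, t-BuLi (2 equiv), Et2O, −78 °C; CeCl3, THF, −78 °C; then 11, −78 °C; then H2O
Reagents that add atoms: none
Why: Bromine–lithium exchange and transmetalation give the weakly basic organocerium reagent 16, which adds 1,2 to the enolisable ketone. The nucleophile should come in over the C4=C5 bridge, whose sp2 carbons keep H5 and C15 in the plane of the bridge, and not over the ethano bridge, which points a C–H bond into the trajectory; this sets C8 with the dienyl group above the alkene, as step 10 requires.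

Step 10
Reactants: 17 (1R,2S,4R)-4,6-dimethyl-2-(3-methylbuta-1,3-dien-2-yl)bicyclo[2.2.2]oct-5-en-2-ol
Product: 21 (5S,10R)-5βH-eudesma-3,7(11)-dien-8-one, via potassium alkoxide 18 (not isolated), via potassium dienolate 19 (not isolated), via deconjugated ketone 20 (not isolated)
Conditions: KH, 18-crown-6, THF, 0 °C to rt; then MeOH, rt; then H2O
Reagents that add atoms: none
Why: KH with 18-crown-6 gives the nearly free alkoxide 18, in which the oxyanion weakens the adjacent C3–C8 bond, and a concerted suprafacial [3,3] shift over the array C6=C7–C8–C3–C4=C5 breaks C3–C8 and forms C5–C6 to give the dienolate 19. This is the anionic oxy-Cope rearrangement, and the closest known reaction type is this very substrate class, 2-alkenylbicyclo[2.2.2]oct-5-en-2-olates going to cis-fused octalone enolates. Ring B (C5–C6–C7–C8–C9–C10) is closed as a six-membered ring in sigmatropic mode through the boat-shaped transition state that the cage enforces, by union of the two least hindered termini, the CH2 group C6 and the CH carbon C5, while ring A is the part of the cage that survives. The only new stereocentre is C5 and it is controlled by the bridgehead C10: C6 is tethered through C8–C9 and can reach C5 only on the alkene face that looks at this bridge, so C6 and C9 end up on one side and H5 and C14 on the other, which is the cis fusion with 5S following from 10R. C10 is not touched, and the stereocentres C3 and C8 of 17 are spent as planned, C3 becoming an alkene carbon and C8 the carbonyl carbon. The selectivity needed is [3,3] over [1,3] shift and over cleavage back to ketone and dienyl anion; it is secured by the placement of the dienyl group over C4=C5 (step 9), by the fact that only C6=C7 is attached to C8 so that a single 1,5-diene exists, and by the irreversible formation of a delocalised dienolate with release of cage strain. Methanol protonates 19 at C7 to give 20 and the methoxide formed carries the double bond into conjugation; only the C12/C13 hydrogens are vinylogously acidic, so the tetrasubstituted C7=C11 enone 21 is the single thermodynamic sink and no stereocentre at C7 has to be handled yet. In one operation the step thus delivers the decalin, the cis fusion, the ketone at C8, the three-carbon branch at C7 and the trisubstituted C3=C4 alkene with C15 in place.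

Step 11
Reactants: 21 (5S,10R)-5βH-eudesma-3,7(11)-dien-8-one
Product: 24 (3R,4S,5S,10R)-4α-acetoxy-3α-hydroxy-5βH-eudesm-7(11)-en-8-one, via iodo acetate 22 (not isolated), via acetoxonium ion 23 (not isolated)
Conditions: I2, AgOAc (2.2 equiv), AcOH, rt, dark; then H2O, 90 °C
Reagents that add atoms: silver acetate CC(=O)[O-].[Ag+]; water O
Why: Woodward cis-hydroxylation: the iodine electrophile bridges the electron-rich C3=C4 bond on the open convex β face (the enone alkene is deactivated), acetate opens the iodonium ion at the tertiary C4 from the α face in the trans-diaxial manner available in conformer S (Fürst–Plattner) to give 22, and silver-assisted displacement of the axial 3β-iodide by the acetate carbonyl gives the α-face ion 23. Water adds to the cationic carbon and the hemi-orthoester collapses to the cis hydroxy acetate, expected as the axial (C4) ester; the position of the acetyl group is of no consequence because step 12 removes it. C3 (R) and C4 (S) are thus set on the concave face by inversion relative to the face chosen by iodine.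

Step 12
Reactants: 24 (3R,4S,5S,10R)-4α-acetoxy-3α-hydroxy-5βH-eudesm-7(11)-en-8-one
Product: 26 (3R,4S,5S,7R,10R)-3α,4α-dihydroxy-5βH,7αH-eudesman-8-one, via saturated hydroxy acetate 25 (not isolated)
Conditions: H2 (1 atm), Pd/C, MeOH, rt; then K2CO3, MeOH, rt
Reagents that add atoms: none
Why: Heterogeneous hydrogenation of an exocyclic isopropylidene ketone, then carbonate methanolysis of the acetate and enolate equilibration of C7 in the same flask. With C4 tetrahedral only conformer S is populated (N would hold C14 and C15 syn-diaxial), and in S the 7β-isopropyl group is equatorial whereas a 7α group would be syn-diaxial with C4, so thermodynamic control should give 7R.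

Step 13
Reactants: 26 (3R,4S,5S,7R,10R)-3α,4α-dihydroxy-5βH,7αH-eudesman-8-one; 27 angelic acid
Product: 29 (3R,4S,5S,7R,10R)-3α-angeloyloxy-4α-hydroxy-5βH,7αH-eudesman-8-one, via mixed anhydride 28 (not isolated)
Conditions: 27, 2,4,6-trichlorobenzoyl chloride, Et3N, toluene, rt; then 26, 80 °C
Reagents that add atoms: none
Why: Yamaguchi-type mixed-anhydride esterification, run without nucleophilic catalyst, the established way to transfer an angeloyl group without Z-to-E isomerisation. Only the equatorial secondary 3α-hydroxyl reacts; the axial tertiary 4α-hydroxyl is too hindered.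

Step 14
Reactants: 29 (3R,4S,5S,7R,10R)-3α-angeloyloxy-4α-hydroxy-5βH,7αH-eudesman-8-one
Product: 30 (3R,4S,5S,7R,10R)-4α-acetoxy-3α-angeloyloxy-5βH,7αH-eudesman-8-one (target)
Conditions: Ac2O, DMAP, Et3N, CH2Cl2, 40 °C
Reagents that add atoms: acetic anhydride CC(=O)OC(C)=O
Why: DMAP-catalysed acetylation, the standard acyl transfer to tertiary alcohols; no stereocentre is touched, C7 already has its thermodynamic configuration, and the α,β-disubstituted angelate is a poor acceptor for DMAP.

## Compound list

1 | 3-methylcyclohex-2-en-1-one | CC1=CC(=O)CCC1 | starting material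
2 | allyltrimethylsilane | C=CC[Si](C)(C)C | starting material
3 | (±)-3-allyl-3-methylcyclohexan-1-one (racemic) | C=CCC1(C)CCCC(=O)C1 | intermediate
4 | (±)-2-(1-methyl-3-oxocyclohexyl)acetic acid (racemic) | CC1(CC(=O)O)CCCC(=O)C1 | intermediate
5 | 4-methylbicyclo[2.2.2]octane-2,6-dione (achiral) | CC12CCC(C(=O)C1)C(=O)C2 | intermediate
6 | (1S,4R,6R)-6-hydroxy-4-methylbicyclo[2.2.2]octan-2-one | C[C@]12CC[C@H](C(=O)C1)[C@H](O)C2 | intermediate
7 | 2,4,6-triisopropylbenzenesulfonohydrazide | CC(C)c1cc(C(C)C)c(S(=O)(=O)NN)c(C(C)C)c1 | starting material
8 | (E)-2,4,6-triisopropylbenzenesulfonylhydrazone of 6 | C[C@]12CC[C@H](/C(=N/NS(=O)(=O)c3c(C(C)C)cc(C(C)C)cc3C(C)C)C1)[C@H](O)C2 | intermediate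
9 | vinyllithium alkoxide (6-lithio-4-methylbicyclo[2.2.2]oct-5-en-2-olate, dilithium) | C[C@]12CC[C@H](C([Li])=C1)[C@H](O[Li])C2 | intermediate
10 | (1R,2R,4R)-4,6-dimethylbicyclo[2.2.2]oct-5-en-2-ol | C[C@]12CC[C@H](C(C)=C1)[C@H](O)C2 | intermediate
11 | (1R,4R)-4,6-dimethylbicyclo[2.2.2]oct-5-en-2-one | C[C@]12CC[C@H](C(C)=C1)C(=O)C2 | intermediate
12 | 2-methylbut-1-en-3-yne | C=C(C)C#C | starting material
13 | 9-[(Z)-2-bromo-3-methylbuta-1,3-dienyl]-9-borabicyclo[3.3.1]nonane | C=C(C)/C(Br)=C/B1C2CCCC1CCC2 | intermediate
14 | 2-bromo-3-methylbuta-1,3-diene | C=C(C)C(Br)=C | intermediate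
15 | 3-methylbuta-1,3-dien-2-yllithium | [Li]C(=C)C(C)=C | intermediate
16 | dichloro(3-methylbuta-1,3-dien-2-yl)cerium | Cl[Ce](Cl)C(=C)C(C)=C | intermediate
17 | (1R,2S,4R)-4,6-dimethyl-2-(3-methylbuta-1,3-dien-2-yl)bicyclo[2.2.2]oct-5-en-2-ol | C[C@]12CC[C@H](C(C)=C1)[C@](O)(C(=C)C(C)=C)C2 | intermediate
18 | potassium alkoxide of 17 | C[C@]12CC[C@H](C(C)=C1)[C@]([O-])(C(=C)C(C)=C)C2.[K+] | intermediate
19 | potassium (5S,10R)-5βH-eudesma-3,7,11-trien-8-olate | CC1=CCC[C@]2(C)CC([O-])=C(C(C)=C)C[C@H]12.[K+] | intermediate
20 | (5S,10R)-5βH-eudesma-3,11-dien-8-one (C7 epimers) | CC1=CCC[C@]2(C)CC(=O)C(C(C)=C)C[C@H]12 | intermediate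
21 | (5S,10R)-5βH-eudesma-3,7(11)-dien-8-one | CC1=CCC[C@]2(C)CC(=O)C(=C(C)C)C[C@H]12 | intermediate
22 | 4α-acetoxy-3β-iodo-5βH-eudesm-7(11)-en-8-one | I[C@H]1CC[C@]2(C)CC(=O)C(=C(C)C)C[C@@H]2[C@]1(C)OC(C)=O | intermediate
23 | 3α,4α-acetoxonium (2-methyl-1,3-dioxolan-2-ylium) ion | O1[C@@H]2CC[C@]3(C)CC(=O)C(=C(C)C)C[C@@H]3[C@]2(C)[O+]=C1C | intermediate
24 | (3R,4S,5S,10R)-4α-acetoxy-3α-hydroxy-5βH-eudesm-7(11)-en-8-one | O[C@@H]1CC[C@]2(C)CC(=O)C(=C(C)C)C[C@@H]2[C@]1(C)OC(C)=O | intermediate
25 | 4α-acetoxy-3α-hydroxy-5βH-eudesman-8-one (C7 epimers) | O[C@@H]1CC[C@]2(C)CC(=O)C(C(C)C)C[C@@H]2[C@]1(C)OC(C)=O | intermediate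
26 | (3R,4S,5S,7R,10R)-3α,4α-dihydroxy-5βH,7αH-eudesman-8-one | O[C@@H]1CC[C@]2(C)CC(=O)[C@@H](C(C)C)C[C@@H]2[C@]1(C)O | intermediate
27 | angelic acid, (Z)-2-methylbut-2-enoic acid | C/C=C(/C)C(=O)O | starting material
28 | angelic 2,4,6-trichlorobenzoic anhydride | C/C=C(/C)C(=O)OC(=O)c1c(Cl)cc(Cl)cc1Cl | intermediate
29 | (3R,4S,5S,7R,10R)-3α-angeloyloxy-4α-hydroxy-5βH,7αH-eudesman-8-one | C/C=C(/C)C(=O)O[C@@H]1CC[C@]2(C)CC(=O)[C@@H](C(C)C)C[C@@H]2[C@]1(C)O | intermediate
30 | (3R,4S,5S,7R,10R)-4α-acetoxy-3α-angeloyloxy-5βH,7αH-eudesman-8-one | C/C=C(/C)C(=O)O[C@@H]1CC[C@]2(C)CC(=O)[C@@H](C(C)C)C[C@@H]2[C@]1(C)OC(C)=O | target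

## Step count and least certain steps

Total step count: 14. Longest linear sequence: 13 steps (1–7 and 9–14); step 8 is a one-step branch.

**Step 10 (key step).**
- Most likely failure: base-induced polymerisation or proton-transfer decay of the dienyl carbinolate competes with a [3,3] shift that is slowed by compression between the isopropenyl group and the cage in the boat array. In addition, any material that added from the wrong carbonyl face in step 9 cannot rearrange.
- Fallback: it sets out from 11 and comes back at 21, and it splits the five-carbon unit. Vinylmagnesium bromide with CeCl3 adds to 11 to give the vinyl carbinol F1, the least hindered substrate of this rearrangement. KH and 18-crown-6 then give the C7-unsubstituted cis-octalone F2. LDA deprotonates F2 at C7 rather than at the neopentyl C9, and ZnCl2 followed by acetone gives the aldol F3. Dehydration of F3 (p-TsOH cat., toluene, reflux) gives 21.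

**Step 11.**
- Most likely failure: the iodonium ion loses a proton (allylic substitution or elimination) in place of acetate capture, because the α face of C4 is crowded by the syn-axial C9. Facial selectivity also erodes if conformer N takes part.
- Fallback: it sets out from 21 and comes back at 26, and it inverts C3 by redox chemistry and not by neighbouring-group displacement. mCPBA epoxidises C3=C4 from the convex face to give the 3β,4β-epoxide F4. Aqueous HClO4 opens F4 at the tertiary C4 with inversion to give the 3β,4α-diol F5. Dess–Martin oxidation of the secondary alcohol gives the 4α-hydroxy-3-ketone F6. NaBH4 in MeOH at low temperature reduces the saturated C3 ketone faster than the tetrasubstituted enone, and from the convex face, to give the 3α,4α-diol F7. The conditions of step 12 then convert F7 into 26.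

**Step 14.**
- Most likely failure: acylation of the axial tertiary hydroxyl is very slow, because it is flanked by C9 and the angelate. Forcing conditions bring ionisation with elimination and Z-to-E drift.
- Fallback: it sets out from 26 and comes back at 30, and it delivers the acetyl group intramolecularly before the angelate is introduced. Trimethyl orthoacetate with camphorsulfonic acid gives the cyclic orthoacetate F8. Brief treatment with aqueous AcOH opens F8 under stereoelectronic control to the axial ester, the 4α-acetoxy-3α-ol F9. Esterification of F9 with 28, as in step 13, gives 30.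

**Step 6.**
- Most likely failure: the vinyl anion is protonated prematurely by solvent or amine, the alkoxide is O-methylated, or the β-oxido hydrazone anion undergoes retro-aldol-type cleavage.
- Fallback: it sets out from 6 and comes back at 10, and it replaces vinyl-anion alkylation by cross-coupling. TBSCl and imidazole give the silyl ether F10. KHMDS then PhNTf2 give the enol triflate F11, with regiochemistry again dictated by the bridgehead. MeMgBr with Fe(acac)3 (cat.) gives the methyl alkene F12, and TBAF gives 10.

**Step 4.**
- Most likely failure: the enantiotopic carbonyl groups are not told apart well enough, the diol forms by over-reduction, or only enzymes of the opposite (Prelog) sense are selective.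
- Fallback: it sets out from 5 and comes back at 11, and it uses the other enantiomer by exchanging the roles of the two bridges. A Prelog-type reductase (baker's yeast) gives the enantiomeric hydroxy ketone F13. Ethylene glycol with PPTS gives the hydroxy ketal F14. Dess–Martin oxidation gives the keto ketal F15. KHMDS then PhNTf2 give the enol triflate F16. MeMgBr with Fe(acac)3 (cat.) gives the methyl alkene ketal F17. Aqueous HCl in acetone then gives 11.

## Further compounds

F1 | step 10 | (1R,2R,4R)-2-ethenyl-4,6-dimethylbicyclo[2.2.2]oct-5-en-2-ol | C[C@]12CC[C@H](C(C)=C1)[C@](O)(C=C)C2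
F2 | step 10 | (5S,10R)-11,12,13-trinor-5βH-eudesm-3-en-8-one | CC1=CCC[C@]2(C)CC(=O)CC[C@H]12
F3 | step 10 | (5S,10R)-11-hydroxy-5βH-eudesm-3-en-8-one (C7 epimers) | CC1=CCC[C@]2(C)CC(=O)C(C(C)(C)O)C[C@H]12
F4 | step 11 | 3β,4β-epoxy-5βH-eudesm-7(11)-en-8-one | O1[C@H]2CC[C@]3(C)CC(=O)C(=C(C)C)C[C@@H]3[C@@]12C
F5 | step 11 | 3β,4α-dihydroxy-5βH-eudesm-7(11)-en-8-one | O[C@H]1CC[C@]2(C)CC(=O)C(=C(C)C)C[C@@H]2[C@]1(C)O
F6 | step 11 | 4α-hydroxy-5βH-eudesm-7(11)-ene-3,8-dione | O=C1CC[C@]2(C)CC(=O)C(=C(C)C)C[C@@H]2[C@]1(C)O
F7 | step 11 | 3α,4α-dihydroxy-5βH-eudesm-7(11)-en-8-one | O[C@@H]1CC[C@]2(C)CC(=O)C(=C(C)C)C[C@@H]2[C@]1(C)O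
F8 | step 14 | 3α,4α-O-(1-methoxyethylidene) derivative of 26 | O1[C@@H]2CC[C@]3(C)CC(=O)[C@@H](C(C)C)C[C@@H]3[C@]2(C)OC1(C)OC
F9 | step 14 | (3R,4S,5S,7R,10R)-4α-acetoxy-3α-hydroxy-5βH,7αH-eudesman-8-one | O[C@@H]1CC[C@]2(C)CC(=O)[C@@H](C(C)C)C[C@@H]2[C@]1(C)OC(C)=O
F10 | step 6 | tert-butyldimethylsilyl ether of 6 | C[C@]12CC[C@H](C(=O)C1)[C@H](O[Si](C)(C)C(C)(C)C)C2
F11 | step 6 | enol triflate of F10 | C[C@]12CC[C@H](C(OS(=O)(=O)C(F)(F)F)=C1)[C@H](O[Si](C)(C)C(C)(C)C)C2
F12 | step 6 | tert-butyldimethylsilyl ether of 10 | C[C@]12CC[C@H](C(C)=C1)[C@H](O[Si](C)(C)C(C)(C)C)C2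
F13 | step 4 | (1R,4S,6S)-6-hydroxy-4-methylbicyclo[2.2.2]octan-2-one | C[C@]12CC[C@H]([C@@H](O)C1)C(=O)C2
F14 | step 4 | ethylene ketal of F13 | C[C@]12CC[C@H]([C@@H](O)C1)C3(OCCO3)C2
F15 | step 4 | 6,6-ethylenedioxy-4-methylbicyclo[2.2.2]octan-2-one (from F14) | C[C@]12CC[C@H](C(=O)C1)C3(OCCO3)C2
F16 | step 4 | enol triflate of F15 | C[C@]12CC[C@H](C(OS(=O)(=O)C(F)(F)F)=C1)C3(OCCO3)C2
F17 | step 4 | ethylene ketal of 11 | C[C@]12CC[C@H](C(C)=C1)C3(OCCO3)C2
A1 | alternative 1 | (5R)-2-methyl-5-(propan-2-yl)cyclohexan-1-one | CC1CC[C@@H](C(C)C)CC1=O
A2 | alternative 1 | pent-1-en-3-one | CCC(=O)C=C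
A3 | alternative 1 | 7β-isopropyl-10β-methyl eudesm-4-en-3-one | CC1=C2C[C@H](C(C)C)CC[C@@]2(C)CCC1=O
A4 | alternative 2 | (3R,1(10)E,4E)-3-hydroxygermacra-1(10),4,7(11)-trien-8-one | C/C1=C\CC(=C(C)C)C(=O)C/C(C)=C/C[C@H]1O
A5 | alternative 2 | 3α,4α-dihydroxy-5αH-eudesm-7(11)-en-8-one (trans-fused) | O[C@@H]1CC[C@]2(C)CC(=O)C(=C(C)C)C[C@H]2[C@]1(C)O
A6 | alternative 3 | tert-butyldimethyl[(3-isopropylbuta-1,3-dien-2-yl)oxy]silane | C=C(O[Si](C)(C)C(C)(C)C)C(=C)C(C)C
A7 | alternative 3 | cis-8-(tert-butyldimethylsilyloxy)-15-nor-5βH-eudesm-7-en-4-one | O=C1CCC[C@]2(C)CC(O[Si](C)(C)C(C)(C)C)=C(C(C)C)C[C@H]12
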